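**Retrosynthetic overview**
1. Target 33 ⇐ acidolysis and lactonisation (C7–O onto C19) of hydroxy ester 31 ⇐ Ni/Cr closure of the C6–C7 bond from (Z)-alkenyl iodide aldehyde 30 (ten-membered ring).
2. 30 ⇐ hydroboration (C11, C12) and Felkin aldol of tert-butyl propanoate (C8, C17) onto α-keto acetal 23 ⇐ acid 19 (C7 added via a diazoketone).
3. Key step: Ireland–Claisen [3,3] rearrangement of the C12 glycolate 16 forms C9–C10 and relays the C12–O stereocentre to C10 and C9.
4. 16 ⇐ allylic alcohol 14 ⇐ (R)-carvone: acylation, dianion alkylation and methylation at C6 (C1), chelate reduction (C2), Criegee rearrangement (C14–OAc), epoxidation and Wharton transposition (C12–O).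
5. Ring order: ring A is bought with carvone, the ten-membered ring is closed in step 19, the γ-lactone last in step 20.

Assumption: locants C1–C20 are those of the briarane skeleton of the target (C1 quaternary, Me-15 on C1, Me-16 on C5, Me-18 on C17, C19 lactone carbonyl, Me-20 on C11); the target as drawn is (1R,2R,5Z,7R,8R,9R,10R,11S,12S,14R,17S).
Assumption: compounds 1, 4, 5, 15 and 24 are bought; the only chiral purchase is (R)-carvone.

Step 1
Reactants: 1 prop-2-yn-1-ol
Product: 2 (Z)-3-iodo-2-methylprop-2-en-1-ol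
Conditions: MeMgBr (2.5 equiv), CuI (10 mol %), Et2O/THF, −10 °C → rt; then I2, −10 °C
Reagents that add atoms: methylmagnesium bromide C[Mg]Br; iodine II
Why: Copper-catalysed carbomagnesiation of the magnesium alkoxide is an anti addition through a five-membered chelate and iodinolysis retains the alkenyl geometry, so iodine ends cis to CH2OH.

Step 2
Reactants: 2 (Z)-3-iodo-2-methylprop-2-en-1-ol
Product: 3 (Z)-3-bromo-1-iodo-2-methylprop-1-ene
Conditions: CBr4, PPh3, CH2Cl2, 0 °C
Reagents that add atoms: carbon tetrabromide BrC(Br)(Br)Br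
Why: Appel bromination of the primary allylic alcohol is an SN2 displacement that leaves the alkenyl iodide and its geometry untouched.

Step 3
Reactants: 4 (R)-carvone; 5 1-acetyl-1H-benzotriazole
Product: 6 (5R)-6-acetyl-2-methyl-5-(prop-1-en-2-yl)cyclohex-2-en-1-one
Conditions: LiN(i-Pr)2 (2.1 equiv), THF, −78 °C; then 5, −78 → 0 °C; aq. NH4Cl
Reagents that add atoms: none
Why: The kinetic C6 lithium enolate of carvone undergoes Claisen-type C-acylation by the N-acylbenzotriazole to give the enolised 1,3-diketone.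

Step 4
Reactants: 6 (5R)-6-acetyl-2-methyl-5-(prop-1-en-2-yl)cyclohex-2-en-1-one; 3 (Z)-3-bromo-1-iodo-2-methylprop-1-ene
Product: 7 (5R)-6-[(Z)-5-iodo-4-methylpent-4-enoyl]-2-methyl-5-(prop-1-en-2-yl)cyclohex-2-en-1-one
Conditions: LiN(i-Pr)2 (2.2 equiv), THF, −78 → 0 °C; then 3, −78 → 0 °C; aq. NH4Cl
Reagents that add atoms: none
Why: Hauser dianion alkylation, in which the second deprotonation occurs at the acetyl methyl group and this terminal carbanion displaces the allylic bromide (SN2) to form C3–C4.

Step 5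
Reactants: 7 (5R)-6-[(Z)-5-iodo-4-methylpent-4-enoyl]-2-methyl-5-(prop-1-en-2-yl)cyclohex-2-en-1-one
Product: 8 C1-methylated diketone (6-methyl trans to the isopropenyl group)
Conditions: K2CO3, MeI, acetone, 40 °C
Reagents that add atoms: iodomethane CI
Why: C-methylation of the potassium 1,3-diketonate occurs on the face opposite the neighbouring isopropenyl group, which sets the quaternary centre C1.

Step 6
Reactants: 8 C1-methylated diketone
Product: 9 C2 hydroxy enone
Conditions: Zn(BH4)2 (0.6 equiv), Et2O, −30 °C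
Reagents that add atoms: none
Why: Chelation-controlled reduction in which zinc bridges both carbonyl oxygens and hydride attacks the more electrophilic saturated side-chain ketone from the methyl face of the chelate (the ring blocks the other face), which sets C2.

Step 7
Reactants: 9 C2 hydroxy enone
Product: 11 enone 2,14-diacetate, via methoxy hydroperoxide 10 (not isolated)
Conditions: O3, CH2Cl2/MeOH (5:1), NaHCO3, −78 °C (indicator end point); then Ac2O, Et3N, 4-(dimethylamino)pyridine (DMAP), CH2Cl2, 0 °C → rt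
Reagents that add atoms: ozone O=[O+][O-]; acetic anhydride CC(=O)OC(C)=O
Why: Ozonolysis of the electron-rich isopropenyl group in methanol gives the methoxy hydroperoxide, whose peracetate undergoes Criegee rearrangement with retention at the migrating ring carbon to give the C14 acetate while the C2 hydroxyl is acetylated in the same flask.

Step 8
Reactants: 11 enone 2,14-diacetate
Product: 12 11,12-epoxy ketone
Conditions: t-BuOOH (decane), DBU, CH2Cl2, 0 °C → rt
Reagents that add atoms: tert-butyl hydroperoxide CC(C)(C)OO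
Why: Weitz–Scheffer nucleophilic epoxidation in which the peroxide anion adds to the enone β-carbon on the face trans to the C14 acetoxy group, as in carvone, which fixes the C12–O bond.

Step 9
Reactants: 12 11,12-epoxy ketone
Product: 14 transposed allylic alcohol (C10=C11 and C12–OH), via epoxy hydrazone 13 (not isolated)
Conditions: N2H4·H2O (3 equiv), AcOH (cat.), MeOH, 0 °C → rt
Reagents that add atoms: none
Why: Wharton transposition, in which the epoxy hydrazone fragments with loss of N2 to place the alkene at C10=C11 and leave the C12 oxygen with unchanged configuration.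

Step 10
Reactants: 14 transposed allylic alcohol; 15 2-[(tert-butyldimethylsilyl)oxy]acetic acid
Product: 16 C12 silyloxyacetate
Conditions: DCC, DMAP (cat.), CH2Cl2, 0 °C → rt
Reagents that add atoms: none
Why: Steglich esterification of the secondary allylic alcohol under neutral conditions that spare the acetates.

Step 11
Reactants: 16 C12 silyloxyacetate
Product: 19 C8 carboxylic acid with C9–OTBS, via silyl ketene acetal 17 (not isolated), via trimethylsilyl ester 18 (not isolated)
Conditions: LiN(SiMe3)2 (1.3 equiv), Me3SiCl, Et3N, THF, −78 °C → 50 °C; then 1 M HCl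
Reagents that add atoms: none
Why: Ireland–Claisen [3,3]-sigmatropic rearrangement in which C9–C10 forms suprafacially on the face that carried the C12 oxygen (sets C10), the silyloxy group points away from ring A in the boat-like transition state (sets C9), and the alkene moves to C11=C12.

Step 12
Reactants: 19 C8 carboxylic acid with C9–OTBS
Product: 21 diazoketone, via mixed anhydride 20 (not isolated)
Conditions: i-BuOCOCl, N-methylmorpholine, THF, −20 °C; then CH2N2, Et2O, 0 °C
Reagents that add atoms: diazomethane C=[N+]=[N-]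
Why: Mixed-anhydride activation and acylation of diazomethane (first stage of an Arndt–Eistert sequence) adds C7 without base, so the acetates and the C9 centre are not disturbed.

Step 13
Reactants: 21 diazoketone
Product: 23 α-keto dimethyl acetal, via glyoxal 22 (not isolated)
Conditions: dimethyldioxirane (1.05 equiv), acetone, −78 °C; then HC(OMe)3, MeOH, pyridinium p-toluenesulfonate, rt
Reagents that add atoms: dimethyldioxirane CC1(C)OO1; trimethyl orthoformate COC(OC)OC
Why: Oxygen-atom transfer to the strongly nucleophilic diazo carbon gives the glyoxal at low temperature before the trisubstituted alkene reacts, and only the aldehyde is acetalised because the ketone is hindered.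

Step 14
Reactants: 23 α-keto dimethyl acetal; 24 tert-butyl propanoate
Product: 25 aldol adduct
Conditions: 24, LiN(i-Pr)2, THF/DMPU, −78 °C; then 23, −78 °C; aq. NH4Cl
Reagents that add atoms: none
Why: Aldol addition of the (Z)-lithium ester enolate, in which Felkin–Anh attack anti to the C9 silyloxy group sets C8 and a Zimmerman–Traxler chair with the large C9 branch equatorial sets C17 (syn).

Step 15
Reactants: 25 aldol adduct
Product: 26 8,9-diol
Conditions: HF·pyridine, pyridine/THF, 0 °C → rt
Reagents that add atoms: none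
Why: Fluoride cleavage of the secondary silyl ether under buffered conditions leaves the acetal, the tert-butyl ester (too hindered to lactonise with the C9 hydroxyl) and the acetates intact.

Step 16
Reactants: 26 8,9-diol
Product: 27 2,9,14-triacetate
Conditions: Ac2O, pyridine, DMAP (cat.), CH2Cl2, rt
Reagents that add atoms: acetic anhydride CC(=O)OC(C)=O
Why: Nucleophile-catalysed acetylation of the secondary C9 hydroxyl, which the tertiary C8 hydroxyl does not undergo.

Step 17
Reactants: 27 2,9,14-triacetate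
Product: 29 C12 alcohol, via alkylborane 28 (not isolated)
Conditions: BH3·SMe2, THF, 0 °C → rt; then H2O2, NaHCO3, H2O, 0 °C
Reagents that add atoms: hydrogen peroxide OO
Why: Hydroboration–oxidation, a syn anti-Markovnikov addition to the trisubstituted ring alkene from the face opposite the pseudoaxial C10 side chain, sets C11 and C12 while the electron-poor alkenyl iodide and the esters react far more slowly.

Step 18
Reactants: 29 C12 alcohol
Product: 30 C7 aldehyde
Conditions: LiBF4, MeCN/H2O, 50 °C
Reagents that add atoms: water O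
Why: Mild Lewis-acid hydrolysis of the dimethyl acetal unmasks the α-hydroxy aldehyde, whose quaternary α-carbon cannot epimerise.

Step 19
Reactants: 30 C7 aldehyde
Product: 31 ten-membered-ring hydroxy tert-butyl ester
Conditions: CrCl2 (10 equiv), NiCl2 (2 mol %), DMSO/THF, rt, 1 mM, slow addition
Reagents that add atoms: none
Why: Nozaki–Hiyama–Kishi reaction, in which the alkenylchromium species formed with retention of the Z geometry adds to the aldehyde held in a chelate with the C8 oxygen, closing the ten-membered ring from the C9 side to give the 7,8-cis diol.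

Step 20
Reactants: 31 ten-membered-ring hydroxy tert-butyl ester
Product: 33 target CNP0195208.4, via seco acid 32 (not isolated)
Conditions: CF3CO2H, CH2Cl2, 0 °C
Reagents that add atoms: none
Why: Acidolysis of the tert-butyl ester followed by spontaneous lactonisation of the γ-hydroxy acid through the C7 hydroxyl, the only hydroxyl that can form a five-membered lactone.

**Compound list**
1 | prop-2-yn-1-ol | C#CCO | starting material
2 | (Z)-3-iodo-2-methylprop-2-en-1-ol | OC/C(C)=C\I | intermediate
3 | (Z)-3-bromo-1-iodo-2-methylprop-1-ene | BrC/C(C)=C\I | intermediate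
4 | (R)-(−)-carvone, (5R)-2-methyl-5-(prop-1-en-2-yl)cyclohex-2-en-1-one | O=C1C(C)=CC[C@@H](C(C)=C)C1 | starting material
5 | 1-acetyl-1H-benzotriazole | CC(=O)n1nnc2ccccc12 | starting material
6 | (5R)-6-acetyl-2-methyl-5-(prop-1-en-2-yl)cyclohex-2-en-1-one (enolised 1,3-diketone, C6 not fixed) | O=C1C(C)=CC[C@@H](C(C)=C)C1C(C)=O | intermediate
7 | (5R)-6-[(Z)-5-iodo-4-methylpent-4-enoyl]-2-methyl-5-(prop-1-en-2-yl)cyclohex-2-en-1-one (enolised, C6 not fixed) | O=C1C(C)=CC[C@@H](C(C)=C)C1C(=O)CC/C(C)=C\I | intermediate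
8 | C1-methylated diketone: 6-methyl derivative of 7, new methyl trans to the isopropenyl group | O=C1C(C)=CC[C@@H](C(C)=C)[C@@]1(C)C(=O)CC/C(C)=C\I | intermediate
9 | C2 hydroxy enone: side-chain ketone of 8 reduced, C2–OH anti to the C1 methyl along C10–C1–C2–C3 | O=C1C(C)=CC[C@@H](C(C)=C)[C@@]1(C)[C@H](O)CC/C(C)=C\I | intermediate
10 | methoxy hydroperoxide: 9 with the isopropenyl group as C(CH3)(OCH3)OOH | O=C1C(C)=CC[C@@H](C(C)(OC)OO)[C@@]1(C)[C@H](O)CC/C(C)=C\I | intermediate (not isolated)
11 | enone 2,14-diacetate: C14 acetoxy in place of isopropenyl (retention), C2 acetate | O=C1C(C)=CC[C@@H](OC(C)=O)[C@@]1(C)[C@H](OC(C)=O)CC/C(C)=C\I | intermediate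
12 | 11,12-epoxy ketone, epoxide trans to the C14 acetoxy group | O=C1[C@]2(C)O[C@@H]2C[C@@H](OC(C)=O)[C@@]1(C)[C@H](OC(C)=O)CC/C(C)=C\I | intermediate
13 | epoxy hydrazone of 12 | NN=C1[C@]2(C)O[C@@H]2C[C@@H](OC(C)=O)[C@@]1(C)[C@H](OC(C)=O)CC/C(C)=C\I | intermediate (not isolated)
14 | transposed allylic alcohol: C10=C11 alkene, C12–OH trans to C14–OAc | C1=C(C)[C@H](O)C[C@@H](OC(C)=O)[C@@]1(C)[C@H](OC(C)=O)CC/C(C)=C\I | intermediate
15 | 2-[(tert-butyldimethylsilyl)oxy]acetic acid | CC(C)(C)[Si](C)(C)OCC(=O)O | starting material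
16 | C12 silyloxyacetate of 14 | C1=C(C)[C@H](OC(=O)CO[Si](C)(C)C(C)(C)C)C[C@@H](OC(C)=O)[C@@]1(C)[C@H](OC(C)=O)CC/C(C)=C\I | intermediate
17 | O-trimethylsilyl ketene acetal of 16 | C1=C(C)[C@H](OC(O[Si](C)(C)C)=CO[Si](C)(C)C(C)(C)C)C[C@@H](OC(C)=O)[C@@]1(C)[C@H](OC(C)=O)CC/C(C)=C\I | intermediate (not isolated)
18 | trimethylsilyl ester of 19 | CC(C)(C)[Si](C)(C)O[C@@H](C(=O)O[Si](C)(C)C)[C@@H]1C(C)=CC[C@@H](OC(C)=O)[C@@]1(C)[C@H](OC(C)=O)CC/C(C)=C\I | intermediate (not isolated)
19 | C8 carboxylic acid: ring A (C11=C12) with CH(OTBS)CO2H on C10, C9 and C10 as in the target | CC(C)(C)[Si](C)(C)O[C@@H](C(=O)O)[C@@H]1C(C)=CC[C@@H](OC(C)=O)[C@@]1(C)[C@H](OC(C)=O)CC/C(C)=C\I | intermediate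
20 | isobutyl carbonic mixed anhydride of 19 | CC(C)(C)[Si](C)(C)O[C@@H](C(=O)OC(=O)OCC(C)C)[C@@H]1C(C)=CC[C@@H](OC(C)=O)[C@@]1(C)[C@H](OC(C)=O)CC/C(C)=C\I | intermediate (not isolated)
21 | diazoketone: CO2H of 19 replaced by C(=O)CH=N2 | CC(C)(C)[Si](C)(C)O[C@@H](C(=O)C=[N+]=[N-])[C@@H]1C(C)=CC[C@@H](OC(C)=O)[C@@]1(C)[C@H](OC(C)=O)CC/C(C)=C\I | intermediate
22 | glyoxal: C8 ketone with C7 aldehyde | CC(C)(C)[Si](C)(C)O[C@@H](C(=O)C=O)[C@@H]1C(C)=CC[C@@H](OC(C)=O)[C@@]1(C)[C@H](OC(C)=O)CC/C(C)=C\I | intermediate (not isolated)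
23 | α-keto dimethyl acetal: C8 ketone with C7 as CH(OMe)2 | CC(C)(C)[Si](C)(C)O[C@@H](C(=O)C(OC)OC)[C@@H]1C(C)=CC[C@@H](OC(C)=O)[C@@]1(C)[C@H](OC(C)=O)CC/C(C)=C\I | intermediate
24 | tert-butyl propanoate | CCC(=O)OC(C)(C)C | starting material
25 | aldol adduct: C8 tertiary alcohol bearing CH(CH3)CO2t-Bu (C17), C7 acetal, C9–OTBS; C8 and C17 as in the target | CC(C)(C)[Si](C)(C)O[C@@H]([C@](O)(C(OC)OC)[C@H](C)C(=O)OC(C)(C)C)[C@@H]1C(C)=CC[C@@H](OC(C)=O)[C@@]1(C)[C@H](OC(C)=O)CC/C(C)=C\I | intermediate
26 | 8,9-diol: 25 without the silyl group | O[C@@H]([C@](O)(C(OC)OC)[C@H](C)C(=O)OC(C)(C)C)[C@@H]1C(C)=CC[C@@H](OC(C)=O)[C@@]1(C)[C@H](OC(C)=O)CC/C(C)=C\I | intermediate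
27 | 2,9,14-triacetate | CC(=O)O[C@@H]([C@](O)(C(OC)OC)[C@H](C)C(=O)OC(C)(C)C)[C@@H]1C(C)=CC[C@@H](OC(C)=O)[C@@]1(C)[C@H](OC(C)=O)CC/C(C)=C\I | intermediate
28 | C12 alkylborane (drawn as the monoalkylborane) | CC(=O)O[C@@H]([C@](O)(C(OC)OC)[C@H](C)C(=O)OC(C)(C)C)[C@@H]1[C@H](C)[C@@H](B)C[C@@H](OC(C)=O)[C@@]1(C)[C@H](OC(C)=O)CC/C(C)=C\I | intermediate (not isolated)
29 | C12 alcohol: ring A saturated, C11 methyl and C12 hydroxyl as in the target | CC(=O)O[C@@H]([C@](O)(C(OC)OC)[C@H](C)C(=O)OC(C)(C)C)[C@@H]1[C@H](C)[C@@H](O)C[C@@H](OC(C)=O)[C@@]1(C)[C@H](OC(C)=O)CC/C(C)=C\I | intermediate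
30 | C7 aldehyde: acetal of 29 hydrolysed | CC(=O)O[C@@H]([C@](O)(C=O)[C@H](C)C(=O)OC(C)(C)C)[C@@H]1[C@H](C)[C@@H](O)C[C@@H](OC(C)=O)[C@@]1(C)[C@H](OC(C)=O)CC/C(C)=C\I | intermediate
31 | ten-membered-ring hydroxy tert-butyl ester: C6–C7 bond closed, C7–OH cis to C8–OH on the ring | CC(=O)O[C@@H]1[C@@H]2[C@H](C)[C@@H](O)C[C@@H](OC(C)=O)[C@@]2(C)[C@H](OC(C)=O)CC/C(C)=C\[C@@H](O)[C@]1(O)[C@H](C)C(=O)OC(C)(C)C | intermediate
32 | seco acid of the target | CC(=O)O[C@@H]1[C@@H]2[C@H](C)[C@@H](O)C[C@@H](OC(C)=O)[C@@]2(C)[C@H](OC(C)=O)CC/C(C)=C\[C@@H](O)[C@]1(O)[C@H](C)C(=O)O | intermediate (not isolated)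
33 | CNP0195208.4, (1R,2R,5Z,7R,8R,9R,10R,11S,12S,14R,17S)-2,9,14-triacetoxy-8,12-dihydroxy briarane 5-ene with the C19–O–C7 γ-lactone | CC(=O)O[C@@H]1[C@@H]2[C@H](C)[C@@H](O)C[C@@H](OC(C)=O)[C@@]2(C)[C@H](OC(C)=O)CC/C(C)=C\[C@H]2OC(=O)[C@@H](C)[C@]12O | target

**Step count**
Total: 20 steps. Longest linear sequence: 19 steps (steps 1, 2 and 4–20, from prop-2-yn-1-ol); 18 steps from (R)-carvone.

**Three steps most likely to fail**

Step 9 (Wharton transposition). The ketone lies between a quaternary carbon and an epoxide carbon, so hydrazone formation may be slow, and hydrazine can attack the acetates. The fallback sets out from 12 and comes back at 16, so step 10 is also replaced. SmI2 in THF/MeOH at −90 °C cleaves the C11–O bond of the epoxy ketone and keeps the C12–O bond, giving the 12-hydroxy-10-ketone F1. NaBH4 in MeOH then gives the 10,12-diol F2. The less hindered C12 hydroxyl is esterified selectively with 15 (DCC, DMAP) to the 10-hydroxy C12 silyloxyacetate F3. Burgess reagent in toluene at 70 °C dehydrates the C10 alcohol towards C11, the only neighbour that carries hydrogen, and gives 16. The C10 and C11 configurations of F1–F3 are left open because both centres become sp2.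

Step 14 (aldol). The ketone is hindered and enolisable at C9, so the lithium enolate may deprotonate instead of adding, and C8/C17 control rests on transition-state models. The fallback sets out from 23 and comes back at 25. It is a Reformatsky reaction with tert-butyl 2-bromopropanoate and activated Zn (Me3SiCl, THF, 0 °C → rt). The zinc enolate is made reductively, no amide base is present, and it is far less basic towards C9–H and the acetates. This fallback makes no new compound (F0).

Step 19 (Ni/Cr ring closure). Ten-membered ring closure can be low-yielding, and the C7 configuration depends on the chelate model. The fallback sets out from 30 and comes back at 31; it corrects C7 but does not replace the ring closure itself. If the closure gives the 7-epimeric hydroxy ester F4, MnO2 in CH2Cl2 oxidises only the allylic C7 alcohol to the ring enone F5. Zn(BH4)2 in Et2O at −30 °C then reduces F5 under chelation with the free C8 hydroxyl, delivering hydride from the outer face to give the 7,8-cis diol 31.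

**Further compounds**
F1 | step 9 | 12-hydroxy-10-ketone from reductive opening of 12 (C11 open) | O=C1C(C)[C@H](O)C[C@@H](OC(C)=O)[C@@]1(C)[C@H](OC(C)=O)CC/C(C)=C\I
F2 | step 9 | 10,12-diol (C10 and C11 open) | OC1C(C)[C@H](O)C[C@@H](OC(C)=O)[C@@]1(C)[C@H](OC(C)=O)CC/C(C)=C\I
F3 | step 9 | 10-hydroxy C12 silyloxyacetate (C10 and C11 open) | OC1C(C)[C@H](OC(=O)CO[Si](C)(C)C(C)(C)C)C[C@@H](OC(C)=O)[C@@]1(C)[C@H](OC(C)=O)CC/C(C)=C\I
F0 | step 14 | none | none
F4 | step 19 | 7-epimer of 31 | CC(=O)O[C@@H]1[C@@H]2[C@H](C)[C@@H](O)C[C@@H](OC(C)=O)[C@@]2(C)[C@H](OC(C)=O)CC/C(C)=C\[C@H](O)[C@]1(O)[C@H](C)C(=O)OC(C)(C)C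
F5 | step 19 | C7 ring enone | CC(=O)O[C@@H]1[C@@H]2[C@H](C)[C@@H](O)C[C@@H](OC(C)=O)[C@@]2(C)[C@H](OC(C)=O)CC/C(C)=C\C(=O)[C@]1(O)[C@H](C)C(=O)OC(C)(C)C
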